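The pyranone ring is cut at C3–C4 and O1–C8a. The feature exploited is that both ring-A carbons ortho to the C4 carbonyl carry oxygen (C8a–O1 and C5–OH), so ring A maps onto a symmetric 2,6-difluoro-4-methoxybenzoyl unit with two equivalent leaving groups. In one operation the lithium enolate of a B-ring aryl ketone already bearing the prenyl chain is C-aroylated and the diketonate oxygen displaces an ortho fluoride, closing ring C and leaving a C5 fluoride for later oxygenation. The precursor is 1-(2,5-diallyloxy-4-methoxyphenyl)-5-methylhex-4-en-1-one; allyl ethers are chosen so that the later C5 allyl ether and both B-ring phenols are released together by neutral Pd(0) catalysis.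

Key step: step 5

Assumption: the target has no stereocentre and rotation about C2–C1' is taken as free, so it is a single achiral compound and no stereocontrol is required.

Step 1
Reactants: 1 2,6-difluoro-4-methoxybenzoic acid
Product: 2 2,6-difluoro-4-methoxybenzoyl chloride
Conditions: (COCl)2, cat. DMF, CH2Cl2, 0 °C → rt; evaporate, use crude
Reagents that add atoms: oxalyl chloride, O=C(Cl)C(=O)Cl
Why: DMF-catalysed conversion of a carboxylic acid into its acyl chloride (Vilsmeier-type activation), to which the aryl fluorides and the methyl ether are inert, with only gaseous by-products so that the crude chloride can be used directly.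

Step 2
Reactants: 3 2-methoxyhydroquinone; 4 acetic acid
Product: 5 1-(2,5-dihydroxy-4-methoxyphenyl)ethan-1-one
Conditions: BF3·OEt2 (3 equiv), AcOH (4, also solvent), 90 °C; then H2O
Reagents that add atoms: none
Why: Boron trifluoride-mediated Friedel–Crafts (Fries-type) C-acetylation of an electron-rich phenol, which should occur at the one ring position that is para to the methoxy group and ortho to a hydroxyl, and should stop after one acylation because the product is held as a deactivated chelate.

Step 3
Reactants: 5 1-(2,5-dihydroxy-4-methoxyphenyl)ethan-1-one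
Product: 6 1-[4-methoxy-2,5-bis(prop-2-en-1-yloxy)phenyl]ethan-1-one
Conditions: allyl bromide (2.5 equiv), K2CO3, DMF, 60 °C, under Ar
Reagents that add atoms: allyl bromide, C=CCBr
Why: Williamson etherification in warm K2CO3/DMF should alkylate both the free 5-OH and the hydrogen-bonded 2-OH, and exclusion of air keeps the deprotonated hydroquinone from oxidising.

Step 4
Reactants: 6 1-[4-methoxy-2,5-bis(prop-2-en-1-yloxy)phenyl]ethan-1-one; 7 prenyl bromide (1-bromo-3-methylbut-2-ene)
Product: 9 1-[4-methoxy-2,5-bis(prop-2-en-1-yloxy)phenyl]-5-methylhex-4-en-1-one, via methyl ketone lithium enolate 8 (not isolated)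
Conditions: LDA (1.05 equiv), THF, −78 °C; then 7 (1.0 equiv), −78 → 0 °C
Reagents that add atoms: none
Why: Alkylation of a preformed lithium enolate (SN2 on a primary allylic bromide), in which only one enolate is possible for the methyl ketone, and full deprotonation at −78 °C followed by a fast-reacting electrophile should keep proton exchange, and with it double alkylation, low.

Step 5
Reactants: 9 1-[4-methoxy-2,5-bis(prop-2-en-1-yloxy)phenyl]-5-methylhex-4-en-1-one; 2 2,6-difluoro-4-methoxybenzoyl chloride
Product: 12 5-fluoro-7-methoxy-2-[4-methoxy-2,5-bis(prop-2-en-1-yloxy)phenyl]-3-(3-methylbut-2-en-1-yl)-4H-chromen-4-one, via ketone lithium enolate 10 (not isolated), via lithium 1,3-diketonate 11 (not isolated)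
Conditions: LiHMDS (2.5 equiv), THF, −78 °C; then 2 (1.1 equiv), −78 °C → rt; then 60 °C
Reagents that add atoms: none
Why: LiHMDS deprotonates 9 to lithium enolate 10, which attacks acyl chloride 2 at carbon (crossed-Claisen C-aroylation, forming C3–C4), and the diketone is deprotonated at once by the surplus base to diketonate 11, whose B-ring-side oxygen adds to a fluorine-bearing carbon and expels fluoride through a Meisenheimer adduct stabilised by the adjacent carbonyl (intramolecular SNAr, forming O1–C8a). The closest known reaction type is the one-pot C-acylation/SNAr annulation of ketone enolates with 2-halobenzoyl chlorides, which gives chromones and, from enaminones, 4-quinolones. The pyranone closes as a six-membered ring by oxygen attack on the arene ipso carbon, a 6-exo-trig addition–elimination. No stereocentre is created, since the sp3 carbon of the transient diketone is planar in 11 and becomes C3 of the chromone. The step needs C- over O-acylation, which the tightly O-bound lithium enolate in THF favours, and any enol ester formed is an acyl donor that remaining enolate converts into the same diketonate. Closure is unambiguous because only the B-side oxygen can reach a C–F carbon through a six-membered transition state, the two fluorines are equivalent, and the methoxy group, meta to both, does not deactivate them; the second fluorine ends up at C5.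

Step 6
Reactants: 12 5-fluoro-7-methoxy-2-[4-methoxy-2,5-bis(prop-2-en-1-yloxy)phenyl]-3-(3-methylbut-2-en-1-yl)-4H-chromen-4-one
Product: 13 7-methoxy-2-[4-methoxy-2,5-bis(prop-2-en-1-yloxy)phenyl]-3-(3-methylbut-2-en-1-yl)-5-(prop-2-en-1-yloxy)-4H-chromen-4-one
Conditions: NaH, allyl alcohol, THF, 0 °C; then 12, DMF, rt → 50 °C
Reagents that add atoms: allyl alcohol, C=CCO
Why: Nucleophilic aromatic substitution (addition–elimination) should succeed because the C5 fluoride is ortho to the C4 carbonyl, which takes up the charge of the Meisenheimer adduct, while O1 and the 7-methoxy group are meta to C5 and do not deactivate it, and C2 is shielded from conjugate attack by its aryl group and the neighbouring prenyl chain.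

Step 7
Reactants: 13 7-methoxy-2-[4-methoxy-2,5-bis(prop-2-en-1-yloxy)phenyl]-3-(3-methylbut-2-en-1-yl)-5-(prop-2-en-1-yloxy)-4H-chromen-4-one
Product: 14 artoindonesianin Q, 5-hydroxy-2-(2,5-dihydroxy-4-methoxyphenyl)-7-methoxy-3-(3-methylbut-2-en-1-yl)-4H-chromen-4-one
Conditions: Pd(PPh3)4 (5 mol %), morpholine (excess), degassed THF, rt → 40 °C, under Ar; dilute aqueous acid work-up
Reagents that add atoms: none
Why: Tsuji–Trost-type deallylation, in which Pd(0) ionises each of the three aryl allyl ethers to a π-allyl complex that morpholine intercepts irreversibly, whereas the C-bound prenyl group has no leaving group and should stay untouched, and the neutral, oxygen-free medium spares the hydroquinone B ring.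

Compound list
1 | 2,6-difluoro-4-methoxybenzoic acid | COc1cc(F)c(C(=O)O)c(F)c1 | starting material
2 | 2,6-difluoro-4-methoxybenzoyl chloride | COc1cc(F)c(C(=O)Cl)c(F)c1 | intermediate
3 | 2-methoxyhydroquinone (2-methoxybenzene-1,4-diol) | COc1cc(O)ccc1O | starting material
4 | acetic acid | CC(=O)O | starting material
5 | 1-(2,5-dihydroxy-4-methoxyphenyl)ethan-1-one | CC(=O)c1cc(O)c(OC)cc1O | intermediate
6 | 1-[4-methoxy-2,5-bis(prop-2-en-1-yloxy)phenyl]ethan-1-one | CC(=O)c1cc(OCC=C)c(OC)cc1OCC=C | intermediate
7 | prenyl bromide (1-bromo-3-methylbut-2-ene) | CC(C)=CCBr | starting material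
8 | lithium 1-[4-methoxy-2,5-bis(prop-2-en-1-yloxy)phenyl]ethen-1-olate (lithium enolate of 6) | [Li+].[O-]C(=C)c1cc(OCC=C)c(OC)cc1OCC=C | intermediate
9 | 1-[4-methoxy-2,5-bis(prop-2-en-1-yloxy)phenyl]-5-methylhex-4-en-1-one | CC(C)=CCCC(=O)c1cc(OCC=C)c(OC)cc1OCC=C | intermediate
10 | lithium 1-[4-methoxy-2,5-bis(prop-2-en-1-yloxy)phenyl]-5-methylhexa-1,4-dien-1-olate (lithium enolate of 9, enolate geometry not specified) | [Li+].[O-]C(=CCC=C(C)C)c1cc(OCC=C)c(OC)cc1OCC=C | intermediate
11 | lithium enolate of 1-[4-methoxy-2,5-bis(prop-2-en-1-yloxy)phenyl]-3-(2,6-difluoro-4-methoxyphenyl)-2-(3-methylbut-2-en-1-yl)propane-1,3-dione (chelated 1,3-diketonate, geometry not specified) | [Li+].[O-]C(=C(CC=C(C)C)C(=O)c1c(F)cc(OC)cc1F)c1cc(OCC=C)c(OC)cc1OCC=C | intermediate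
12 | 5-fluoro-7-methoxy-2-[4-methoxy-2,5-bis(prop-2-en-1-yloxy)phenyl]-3-(3-methylbut-2-en-1-yl)-4H-chromen-4-one | COc1cc(F)c2c(=O)c(CC=C(C)C)c(-c3cc(OCC=C)c(OC)cc3OCC=C)oc2c1 | intermediate
13 | 7-methoxy-2-[4-methoxy-2,5-bis(prop-2-en-1-yloxy)phenyl]-3-(3-methylbut-2-en-1-yl)-5-(prop-2-en-1-yloxy)-4H-chromen-4-one | COc1cc(OCC=C)c2c(=O)c(CC=C(C)C)c(-c3cc(OCC=C)c(OC)cc3OCC=C)oc2c1 | intermediate
14 | artoindonesianin Q, 5-hydroxy-2-(2,5-dihydroxy-4-methoxyphenyl)-7-methoxy-3-(3-methylbut-2-en-1-yl)-4H-chromen-4-one (achiral) | COc1cc(O)c2c(=O)c(CC=C(C)C)c(-c3cc(O)c(OC)cc3O)oc2c1 | target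

Total step count: 7. Longest linear sequence: 6 steps (steps 2–7, from 3 to 14); step 1 is a one-step side branch.

Steps most likely to fail

Step 5. Acylation may take place on oxygen of the hindered trisubstituted enolate or on the amide base instead of on carbon, and ring closure may stall at the lithium-chelated diketonate. The fallback sets out from 6 and 2 and returns at 12. The unhindered enolate 8 (LiHMDS, THF, −78 °C) would be C-aroylated by 2 and quenched cold to give 1-[4-methoxy-2,5-bis(prop-2-en-1-yloxy)phenyl]-3-(2,6-difluoro-4-methoxyphenyl)propane-1,3-dione F1. The acidic methylene of this 1,3-diketone would then be C-prenylated with 7 (K2CO3, acetone, rt) to give 1-[4-methoxy-2,5-bis(prop-2-en-1-yloxy)phenyl]-3-(2,6-difluoro-4-methoxyphenyl)-2-(3-methylbut-2-en-1-yl)propane-1,3-dione F2. This would be cyclised in a separate SNAr step (K2CO3, DMF, 80 °C) to 12.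

Step 6. Displacement at the crowded peri position may be slow, and reversible alkoxide addition at C2 followed by opening of the pyranone may erode the material. The fallback sets out from 2, uses 9 as before and returns at 13; it places the C5 oxygen on the benzoyl unit before the ring is built. Treatment of 2 with sodium prop-2-en-1-olate (2.2 equiv, THF, 0 °C → 40 °C) should give prop-2-en-1-yl 2,6-difluoro-4-methoxybenzoate F3 and then, by ester-activated SNAr of one ortho fluoride, prop-2-en-1-yl 2-fluoro-4-methoxy-6-(prop-2-en-1-yloxy)benzoate F4. Saponification (LiOH, aqueous THF; then dilute HCl) would give 2-fluoro-4-methoxy-6-(prop-2-en-1-yloxy)benzoic acid F5, and (COCl)2/cat. DMF would give 2-fluoro-4-methoxy-6-(prop-2-en-1-yloxy)benzoyl chloride F6. Acylation of enolate 10 with this chloride under the conditions of step 5 would pass through the lithium enolate of 1-[4-methoxy-2,5-bis(prop-2-en-1-yloxy)phenyl]-3-[2-fluoro-4-methoxy-6-(prop-2-en-1-yloxy)phenyl]-2-(3-methylbut-2-en-1-yl)propane-1,3-dione F7, whose only fluoride is displaced on ring closure to give 13 directly.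

Step 4. Proton transfer between the product ketone and unreacted enolate may lead to double prenylation and returned 6. The fallback sets out from 6 and returns at 9; it uses an azaenolate, which alkylates once. Condensation of 6 with 1,1-dimethylhydrazine (cat. AcOH, EtOH, reflux) would give 1-[4-methoxy-2,5-bis(prop-2-en-1-yloxy)phenyl]ethan-1-one N,N-dimethylhydrazone F8. Deprotonation (LDA, THF, 0 °C) and alkylation with 7 (−78 °C → rt) would give 1-[4-methoxy-2,5-bis(prop-2-en-1-yloxy)phenyl]-5-methylhex-4-en-1-one N,N-dimethylhydrazone F9, and two-phase hydrolysis with aqueous oxalic acid/Et2O would release 9.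

Further compounds
F1 | step 5 | 1-[4-methoxy-2,5-bis(prop-2-en-1-yloxy)phenyl]-3-(2,6-difluoro-4-methoxyphenyl)propane-1,3-dione | COc1cc(F)c(C(=O)CC(=O)c2cc(OCC=C)c(OC)cc2OCC=C)c(F)c1
F2 | step 5 | 1-[4-methoxy-2,5-bis(prop-2-en-1-yloxy)phenyl]-3-(2,6-difluoro-4-methoxyphenyl)-2-(3-methylbut-2-en-1-yl)propane-1,3-dione | COc1cc(F)c(C(=O)C(CC=C(C)C)C(=O)c2cc(OCC=C)c(OC)cc2OCC=C)c(F)c1
F3 | step 6 | prop-2-en-1-yl 2,6-difluoro-4-methoxybenzoate | COc1cc(F)c(C(=O)OCC=C)c(F)c1
F4 | step 6 | prop-2-en-1-yl 2-fluoro-4-methoxy-6-(prop-2-en-1-yloxy)benzoate | COc1cc(F)c(C(=O)OCC=C)c(OCC=C)c1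
F5 | step 6 | 2-fluoro-4-methoxy-6-(prop-2-en-1-yloxy)benzoic acid | COc1cc(F)c(C(=O)O)c(OCC=C)c1
F6 | step 6 | 2-fluoro-4-methoxy-6-(prop-2-en-1-yloxy)benzoyl chloride | COc1cc(F)c(C(=O)Cl)c(OCC=C)c1
F7 | step 6 | lithium enolate of 1-[4-methoxy-2,5-bis(prop-2-en-1-yloxy)phenyl]-3-[2-fluoro-4-methoxy-6-(prop-2-en-1-yloxy)phenyl]-2-(3-methylbut-2-en-1-yl)propane-1,3-dione | [Li+].[O-]C(=C(CC=C(C)C)C(=O)c1c(F)cc(OC)cc1OCC=C)c1cc(OCC=C)c(OC)cc1OCC=C
F8 | step 4 | 1-[4-methoxy-2,5-bis(prop-2-en-1-yloxy)phenyl]ethan-1-one N,N-dimethylhydrazone | CC(=NN(C)C)c1cc(OCC=C)c(OC)cc1OCC=C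
F9 | step 4 | 1-[4-methoxy-2,5-bis(prop-2-en-1-yloxy)phenyl]-5-methylhex-4-en-1-one N,N-dimethylhydrazone | CC(C)=CCCC(=NN(C)C)c1cc(OCC=C)c(OC)cc1OCC=C
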